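(The numbers are invented; no experiment stands behind them.)

The constants below describe a catalyst round and a reagent that also condenses with itself, and the flasks differ in the free catalyst charged.

    catalyst intermediate B → free catalyst + target (k1 = 0.013 min⁻¹)
    2 reagent → self-condensation product (k2 = 0.0018 M⁻¹ min⁻¹)
    2 catalyst intermediate B ⇌ resting dimer, settled at all times (K3 = 240 M⁻¹)
    starting material + free catalyst ⇌ catalyst intermediate A (K4 = 3.5 M⁻¹, k4 = 0.55 M⁻¹ min⁻¹)
    reagent + catalyst intermediate A → catalyst intermediate B (k5 = 0.075 M⁻¹ min⁻¹)

| setting | noon | midnight | winter |
|---|---|---|---|
| starting material | 0.11 M | 0.11 M | 0.11 M |
| reagent | 0.165 M | 0.165 M | 0.165 M |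
| free catalyst | 3.0 mM | 6.0 mM | 12 mM |
| time | 30 h | 30 h | 30 h |

- percentages count the starting material that a species holds: one resting dimer counts as two
- two of one species on the left: rate k times its square, two consumed each time
- "hardly changes" means that all values lie within two and a half points (for a concentration: within two and a half percent of the largest)
- run time (noon): 30 h

* amount of target at the end, in percent of the starting material charged for noon, midnight, winter, in this order
* how that number moves from the first to the last of them (rises, then falls / falls, then rises / rises all the way / falls all the way / hardly changes)

Following one catalyst molecule, the question is what part of its time it spends ready to take reagent. Take the main step first. With the whole catalyst waiting as catalyst intermediate A and reagent held at its charge, noon reckons to 60.8 % target.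

Now add the round. Catalyst intermediate A falls apart at 0.157 min⁻¹, faster than it takes charged reagent at 0.0124 min⁻¹, so the binding of starting material to free catalyst stays near balance and, with starting material at its charge, catalyst intermediate A stands at g = 0.385 times free catalyst. With reagent at its charge, catalyst intermediate B forms at that same 0.0124 min⁻¹ per catalyst intermediate A and leaves at 0.013 min⁻¹, so it stands at h = 0.952 times catalyst intermediate A. Free catalyst, catalyst intermediate A and catalyst intermediate B therefore stand as one to g to g·h, and free catalyst, more abundant than either, is the resting state. The working share, g over the sum of those three terms with resting dimer set aside for now, is the part of the catalyst standing as catalyst intermediate A: 22.0 %. It cuts the noon figure to 13.4 %.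

Next add self-condensation, which at noon removes reagent faster than the round does. Taken alone it makes the charge stand to the reagent left as one + x to one, with x = 1.07 at the end of the run, and mean reagent is then ln(one + x)/x = 0.680 of the charge. Target becomes 9.08 % at noon, 18.2 % at midnight and 36.3 % in winter.

Last, target drawn off lowers starting material and with it g. Taking starting material at its charge less half the target gives 0.368, 0.350 and 0.315. The reckoning then stands at 8.84 %, 17.2 % and 32.2 %, rising all the way but less than in proportion. Resting dimer is still uncounted: a rough estimate for the start, from catalyst intermediate B as reckoned without it, puts 6.30 % of the catalyst there at noon and more in winter, 25.2 %, so the winter figure is less safe than the noon one.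

The forecast gives 8.2 %, 15 % and 25 %, rises all the way, lower than this reckoning in each flask, holding that “the gain is less than proportional”.

The simulation gives 8.33 %, 15.4 % and 27.1 %: rises all the way.

At noon, at 30.0 h, catalyst intermediate A takes reagent at 0.00560 min⁻¹, slower than catalyst intermediate B leaves at 0.013 min⁻¹; with the amounts then standing the working share comes to 23.3 %, and 22.4 % stands as catalyst intermediate A. In winter, at 30.0 h, starting material at 69.8 % and reagent at 38.4 % give a working share of 19.7 %, 18.6 % stands there, and target lies at 27.1 % against the reckoned 32.2 %, with reagent below the 48.3 % that self-condensation by itself leaves.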